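**Retrosynthetic overview**

1. The target is cut at the bond between the bridging CH2 and C3 of the pyranone. 6-Ethyl-4-hydroxy-5-methyl-2-pyranone adds as a carbon nucleophile to the o-quinone methide of the chromene half, which is made in the same flask from the 8-unsubstituted chromene and a one-carbon iminium salt (three components, two C–C bonds at the central carbon).
2. Enabling feature: the CH2 sits on C8 of the benzene ring of the chromene, ortho to the free C7–OH, so this ring can be dearomatised to a C7=O/C8=CH2 o-quinone methide. Its partner, C3 of the 4-hydroxy-2-pyranone ring, lies between the C2 lactone carbonyl and the C4 enol and is an acidic, soft carbon nucleophile.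
3. Chromene half: the benzene ring is bought as phloroglucinol and C-acylated. The 2H-pyran ring is closed by Au(I) 6-endo hydroarylation of the para-O-(1,1-dimethylpropargyl) ether, which fixes the ring oxygen para to the ketone.
4. Pyranone half: the ring is built in one operation from the silyl enol ether of pentan-3-one and malonyl dichloride.
5. Order of ring formation: 2H-pyran of the chromene (step 3), 2-pyranone (step 5), then union of the two ring systems (step 6).

Key step: step 6

Assumption: the target has no stereocentre; the only stereo-element in the route, the double-bond geometry of the enolate and silyl enol ether of pentan-3-one, is lost in step 5, so the E/Z mixture is carried through (major E isomer drawn).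

**Route**

Step 1
Reactants: 1 phloroglucinol (benzene-1,3,5-triol); 2 2-methylpropanoyl chloride (isobutyryl chloride)
Product: 3 2-methyl-1-(2,4,6-trihydroxyphenyl)propan-1-one
Conditions: AlCl3 (3.5 equiv), PhNO2/CH2Cl2, 0 → 45 °C; then ice/aq. HCl
Reagents that add atoms: none
Why: Friedel–Crafts C-acylation of the very electron-rich, threefold-symmetric triol should stop at the mono-ketone, because the first acyl group deactivates the ring and any O-acylated material undergoes Fries rearrangement under AlCl3.

Step 2
Reactants: 3 2-methyl-1-(2,4,6-trihydroxyphenyl)propan-1-one; 4 3-chloro-3-methylbut-1-yne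
Product: 5 1-[2,6-dihydroxy-4-(2-methylbut-3-yn-2-yloxy)phenyl]-2-methylpropan-1-one
Conditions: K2CO3 (1.1 equiv), KI (cat.), CuI (cat.), acetone, 50 °C, N2
Reagents that add atoms: none
Why: Copper-assisted Williamson-type propargylic etherification should alkylate only the para hydroxyl, which is the most acidic and least hindered one (the ortho hydroxyls are held by the ketone), and 50 °C is too low for a Claisen rearrangement of the ether.

Step 3
Reactants: 5 1-[2,6-dihydroxy-4-(2-methylbut-3-yn-2-yloxy)phenyl]-2-methylpropan-1-one
Product: 6 1-(5,7-dihydroxy-2,2-dimethyl-2H-chromen-6-yl)-2-methylpropan-1-one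
Conditions: [JohnPhosAu(MeCN)]SbF6 (2 mol%), CH2Cl2, rt
Reagents that add atoms: none
Why: Gold(I)-catalysed intramolecular hydroarylation (6-endo-dig Friedel–Crafts-type attack of the arene carbon ortho to the ether oxygen on the π-activated terminal alkyne carbon, then protodeauration) should close the 2H-pyran; the two ortho carbons are equivalent by symmetry, and because the O–CMe2 bond is never broken the ring oxygen is necessarily the one para to the ketone.

Step 4
Reactants: 7 pentan-3-one
Product: 9 (E)-trimethyl(pent-2-en-3-yloxy)silane, via lithium enolate 8 (not isolated)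
Conditions: LDA (1.05 equiv), THF, −78 °C; then TMSCl, −78 °C → rt
Reagents that add atoms: chlorotrimethylsilane, C[Si](C)(C)Cl
Why: Kinetic enolisation of the symmetrical ketone and O-silylation of the lithium enolate (silyl enol ether formation) raise no regiochemical question, and the E/Z ratio is irrelevant because the geometry disappears in step 5.

Step 5
Reactants: 9 (E)-trimethyl(pent-2-en-3-yloxy)silane; 10 propanedioyl dichloride (malonyl dichloride)
Product: 12 6-ethyl-4-hydroxy-5-methyl-2H-pyran-2-one, via keto acid chloride 11 (not isolated)
Conditions: Et2O, −78 °C → rt; aqueous work-up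
Reagents that add atoms: none
Why: Effenberger-type pyranone synthesis: uncatalysed C-acylation of the silyl enol ether by the highly electrophilic malonyl dichloride (loss of TMSCl) gives the 3,5-dioxo acid chloride 11, whose C5 enol oxygen should acylate intramolecularly (lactonisation, loss of HCl) to the aromatic 4-hydroxy-2-pyranone.

Step 6
Reactants: 6 1-(5,7-dihydroxy-2,2-dimethyl-2H-chromen-6-yl)-2-methylpropan-1-one; 13 N,N-dimethylmethyleneiminium iodide (Eschenmoser's salt); 12 6-ethyl-4-hydroxy-5-methyl-2H-pyran-2-one
Product: 16 3-{[5,7-dihydroxy-2,2-dimethyl-6-(2-methylpropanoyl)-2H-chromen-8-yl]methyl}-6-ethyl-4-hydroxy-5-methyl-2H-pyran-2-one (target CNP0266853.0), via Mannich base 14 (not isolated), via o-quinone methide 15 (not isolated)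
Conditions: 13 (1.0 equiv), NaOAc (1.0 equiv), MeCN, 0 °C → rt; then 12 (1.2 equiv), 80 °C
Reagents that add atoms: none
Why: The iminium 13 aminomethylates C8, the only unsubstituted carbon of the benzene ring of 6 (phenolic Mannich reaction), and on warming in the acetate buffer the Mannich base 14 should expel dimethylamine through the C7 hydroxyl (E1cB) to give o-quinone methide 15, whose exocyclic CH2 is attacked by C3 of the enolate of pyranone 12 (pKa about 5) in a conjugate addition driven by rearomatisation of the benzene ring. The closest known reaction type is the alkylation of 4-hydroxy-2-pyranones, 4-hydroxycoumarins and other 1,3-dicarbonyl C–H acids by o-quinone methides released thermally from o-hydroxybenzyl amines or acetates of acylphenols, here run as a three-component Mannich-type union in one flask. No ring is closed and no stereocentre is formed, the target being achiral. The step needs one unsymmetrical C–C coupling at the methylene carbon (C- rather than O-alkylation of the pyranone, and no bis-pyranyl or bis-aryl methane): 6 offers a single aromatic C–H, so 14 has no nucleophilic carbon left to compete for 15; the iminium is consumed before 12 is added, so no methylene-pyrandione can form; and C3 is the only carbon nucleophile of 12, while any O-adduct should revert to 15 under the conditions and funnel to the C-linked, rearomatised product.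

**Compound list**

1 | phloroglucinol (benzene-1,3,5-triol) | Oc1cc(O)cc(O)c1 | starting material
2 | 2-methylpropanoyl chloride (isobutyryl chloride) | CC(C)C(=O)Cl | starting material
3 | 2-methyl-1-(2,4,6-trihydroxyphenyl)propan-1-one | CC(C)C(=O)c1c(O)cc(O)cc1O | intermediate
4 | 3-chloro-3-methylbut-1-yne | CC(C)(Cl)C#C | starting material
5 | 1-[2,6-dihydroxy-4-(2-methylbut-3-yn-2-yloxy)phenyl]-2-methylpropan-1-one | CC(C)C(=O)c1c(O)cc(OC(C)(C)C#C)cc1O | intermediate
6 | 1-(5,7-dihydroxy-2,2-dimethyl-2H-chromen-6-yl)-2-methylpropan-1-one | CC(C)C(=O)c1c(O)cc2OC(C)(C)C=Cc2c1O | intermediate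
7 | pentan-3-one | CCC(=O)CC | starting material
8 | lithium (E)-pent-2-en-3-olate | [Li+].C/C=C(\CC)[O-] | intermediate (not isolated)
9 | (E)-trimethyl(pent-2-en-3-yloxy)silane (major isomer of an E/Z mixture) | C/C=C(\CC)O[Si](C)(C)C | intermediate
10 | propanedioyl dichloride (malonyl dichloride) | O=C(Cl)CC(=O)Cl | starting material
11 | 4-methyl-3,5-dioxoheptanoyl chloride | CCC(=O)C(C)C(=O)CC(=O)Cl | intermediate (not isolated)
12 | 6-ethyl-4-hydroxy-5-methyl-2H-pyran-2-one | CCc1oc(=O)cc(O)c1C | intermediate
13 | N,N-dimethylmethyleneiminium iodide (Eschenmoser's salt) | C[N+](C)=C.[I-] | starting material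
14 | 1-{8-[(dimethylamino)methyl]-5,7-dihydroxy-2,2-dimethyl-2H-chromen-6-yl}-2-methylpropan-1-one | CC(C)C(=O)c1c(O)c(CN(C)C)c2OC(C)(C)C=Cc2c1O | intermediate (not isolated)
15 | 5-hydroxy-2,2-dimethyl-8-methylidene-6-(2-methylpropanoyl)-2H-chromen-7(8H)-one (o-quinone methide) | C=C1C(=O)C(C(=O)C(C)C)=C(O)C2=C1OC(C)(C)C=C2 | intermediate (not isolated)
16 | 3-{[5,7-dihydroxy-2,2-dimethyl-6-(2-methylpropanoyl)-2H-chromen-8-yl]methyl}-6-ethyl-4-hydroxy-5-methyl-2H-pyran-2-one | CCc1oc(=O)c(Cc2c(O)c(C(=O)C(C)C)c(O)c3c2OC(C)(C)C=C3)c(O)c1C | target

**Step count and risks**

Total steps: 6. Longest linear sequence: 4 steps (steps 1, 2, 3 and 6 from phloroglucinol); the pyranone branch is 3 steps (4, 5 and 6).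

Steps most likely to fail:

1. Step 6. What may go wrong: aminomethylation of C8 may be slow or incomplete, so that residual iminium is transferred to the pyranone and symmetric coupling takes over; or amine elimination may be sluggish, so that prolonged heating scrambles the methylene bridge by retro-Michael reaction. The fallback inverts the polarity of the union; it sets out from 12 (with 6 and 13) and comes back at 16. Pyranone 12 is treated with 13 and NaOAc in MeCN in the presence of a slight excess of chromene 6. The pyranone is aminomethylated at C3 to 3-[(dimethylamino)methyl]-6-ethyl-4-hydroxy-5-methyl-2H-pyran-2-one F1, which should lose dimethylamine on gentle warming to 6-ethyl-5-methyl-3-methylidene-2H-pyran-2,4(3H)-dione F2. This doubly activated Michael acceptor is attacked by C8 of 6 as a phenol carbon nucleophile, and tautomerisation gives 16. The bond made last is then the one between CH2 and C8 of the chromene.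

2. Step 2. What may go wrong: C-propargylation or over-alkylation of the polyphenol, or oxidative coupling of the terminal alkyne under copper. The fallback sets out from 3 and comes back at 6, bypassing steps 2 and 3. Ketone 3 is heated with 3-methylbut-2-enal and ethylenediammonium diacetate (cat.) in toluene (or in pyridine at 110 °C). Knoevenagel-type condensation at a ring carbon followed by oxa-6π electrocyclisation should give chromene 6 directly. Ring closure through an ortho oxygen can compete in this variant, so the regioisomeric chromene would have to be removed by chromatography.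

3. Step 3. What may go wrong: ionisation of the tertiary propargylic C–O bond by the cationic gold with loss of the side chain, or sequestration of the catalyst by the chelating hydroxy ketone. The fallback sets out from 5 and comes back at 6. Ether 5 is acetylated (Ac2O, pyridine, DMAP) to 2-(2-methylpropanoyl)-5-(2-methylbut-3-yn-2-yloxy)-1,3-phenylene diacetate F3. Heating F3 in o-xylene at 140 °C should trigger the aromatic propargyl Claisen rearrangement, enolisation, [1,5]-hydrogen shift and oxa-6π electrocyclisation to 2,2-dimethyl-6-(2-methylpropanoyl)-2H-chromene-5,7-diyl diacetate F4. After the Claisen step only the para oxygen carries a hydrogen, so ring closure can occur only through it. Methanolysis (K2CO3, MeOH, rt) then gives 6.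

Further compounds
F1 | step 6 | 3-[(dimethylamino)methyl]-6-ethyl-4-hydroxy-5-methyl-2H-pyran-2-one | CCc1oc(=O)c(CN(C)C)c(O)c1C
F2 | step 6 | 6-ethyl-5-methyl-3-methylidene-2H-pyran-2,4(3H)-dione | CCC1=C(C)C(=O)C(=C)C(=O)O1
F0 | step 2 | none | none
F3 | step 3 | 2-(2-methylpropanoyl)-5-(2-methylbut-3-yn-2-yloxy)-1,3-phenylene diacetate | CC(C)C(=O)c1c(OC(C)=O)cc(OC(C)(C)C#C)cc1OC(C)=O
F4 | step 3 | 2,2-dimethyl-6-(2-methylpropanoyl)-2H-chromene-5,7-diyl diacetate | CC(C)C(=O)c1c(OC(C)=O)cc2OC(C)(C)C=Cc2c1OC(C)=O
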